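The small charge here was the protic impurity, 0.120 M against 0.720 M of coupling partner and 1.2 M of substrate, and I wanted its price in product.

| flask | substrate | coupling partner | protic impurity | free catalyst | remark | time |
|---|---|---|---|---|---|---|
| birch | 1.2 M | 0.720 M | 0.120 M | 7.6 mM | a single well-mixed tank run continuously and read at steady state, 2.5 h in it on average |  |
| ash | 1.2 M | 0.720 M (fed, over 2.00 h) | 0.120 M | 7.6 mM | all but coupling partner at the start; coupling partner goes in evenly over 2.00 h, the run ends at 2.5 h | 2.5 h |
| larch | 1.2 M (fed, over 2.00 h) | 0.720 M | 0.120 M | 7.6 mM | a stirred flask in which substrate is dosed at a steady rate over 2.00 h without added volume, worked up at 2.5 h | 2.5 h |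
| elm | 1.2 M | 0.720 M | 0.120 M | 7.6 mM | everything together in a closed stirred flask, run for 2.5 h | 2.5 h |

* the set-up with the highest amount of product at the outlet or at the end, in percent of the substrate put in ("none" if the first two lie within 2 percentage points) (birch / ash / larch / elm / none)
* amount of product at the outlet or at the end, in percent of the substrate put in, birch
* amount of product at the outlet or at the end, in percent of the substrate put in, ash
* amount of product at the outlet or at the end, in percent of the substrate put in, larch
* amount of product at the outlet or at the end, in percent of the substrate put in, elm

- the stated concentrations are those of everything mixed, before any reaction; amounts are the same in each set-up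
- the feed brings no volume worth counting
- run time (ash): 2.5 h

    catalyst intermediate C → released group + catalyst intermediate D (k1 = 0.404 s⁻¹)
    coupling partner + protic impurity → quenched reagent (k2 = 0.222 M⁻¹ s⁻¹)
    catalyst intermediate A → catalyst intermediate B (k3 = 0.514 s⁻¹)
    substrate + catalyst intermediate B → catalyst intermediate C (k4 = 3.02 M⁻¹ s⁻¹)
    coupling partner + free catalyst → catalyst intermediate A (k5 = 2.37 M⁻¹ s⁻¹)
    free catalyst ⇌ dormant form (K6 = 6.36, k6 = 0.00288 s⁻¹)
    catalyst intermediate D → free catalyst + product (k7 = 0.147 s⁻¹)

Free catalyst takes up coupling partner and carries it round to product, one for each substrate. Coupling partner is therefore the limiting reagent, and my upper bound was 60.0% of the substrate, with the impurity taking nothing. Each impurity destroys one coupling partner, so my lower bound, given time, was 50.0%, the net partner ratio: coupling partner less protic impurity, over substrate.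

At the start of elm, free catalyst used coupling partner at 0.68 times the rate of the impurity. But the impurity thins as it reacts. Even with the catalyst wholly free, 0.0614% of the impurity remains once the net partner has passed, hardly any, so in ash, larch and elm the upper bound closed onto the lower.

For time, I took free catalyst at its equilibrium share, 13.6%. Coupling partner is then taken up at 0.00245 s⁻¹, a half-life of 4.72 min, shorter than the 0.500 h after the feeds end. So I put elm at 50.0%, ash at 50.0% and larch at 50.0%. Birch keeps back a share of one over one plus uptake times mean stay, which gave 47.8%.

The forecast gave 48.1% for birch, a little above mine, 49.9% for ash, about my lower bound, and 50% for larch and 50% for elm, on it. Its verdict was none, the cycle being “fast enough for the batch and fed runs to reach it”.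

The simulation gave 48.1% for birch, 50.0% for ash, 50.0% for larch and 50.0% for elm, and the verdict none.

One way to put the forecast wrong for elm was to move the net ratio. Elm's answer shifted by 5 points at 0.660 M or 0.780 M of coupling partner, where that ratio reads 45.0% and 55.0%. The neighbouring flask, elm with 1.2 M of coupling partner, has a net ratio of 90.0%. It gave 90.0% of product and ended with 10.0% of its substrate.

The constants are made up; the result is computed.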